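The cyclohexenone ring (C1 carbonyl, C2=C3, C4 carbinol, C5 quaternary carbinol, C6 methylene) is read as the 6π-electrocyclization product of the 3-oxidohexatriene C4=C3–C2=C1(O–)–C6=C5. One anionic cascade builds it from an acyclic (Z)-3-iodoallyl ester: iodine–lithium exchange, transfer of the acyl carbon C1 from O4 to C2 (C1–C2), Brook shift of the silyl group from C4 to O4, and disrotatory ring closure (C4–C5). It exploits the vinylogous C1(=O)–C2=C3–C4–O unit and the 1,3-dioxygenation C1/C5; the O4–C1 ester tether, absent from the target, is cleaved in the event. Enol ether geometry sets the trans-diol; a lipase resolution sets the absolute configuration.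

Key step: step 8

Remark: the target is read as (4S,5S): the hydroxyl groups on C4 and C5 are trans, and the C4 hydroxyl is cis to the (16E)-nonadec-16-enyl chain. O1, O4 and O5 are the oxygens on C1, C4 and C5.
Remark: the key step gives the racemate, so the single enantiomer is reached only by the resolution in step 10, which can deliver at most half of the material. Racemic compounds with two stereocentres are written as both enantiomers joined by a dot; the lone C4 centre of 8–15 is racemic and left undefined.

Step 1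
Reactants: 1 16-bromohexadecanoic acid; 2 but-1-yne
Product: 3 icos-17-ynoic acid
Conditions: 2 (3.5 equiv), n-BuLi (3.2 equiv), THF/DMPU, −78 → 0 °C; then 1, 0 → 20 °C; aq. HCl
Reagents that add atoms: none
Why: Deprotonated 2 should displace the primary bromide of 1, which is present as its inert lithium carboxylate (SN2 alkylation of an acetylide), placing the triple bond where the chain alkene is needed.

Step 2
Reactants: 3 icos-17-ynoic acid
Product: 4 (17E)-icos-17-enoic acid
Conditions: Li, NH3 (l)/THF, −33 °C; NH4Cl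
Reagents that add atoms: none
Why: Dissolving-metal reduction of an internal alkyne passes through the trans vinyl radical anion and should give only the E alkene, while the carboxylate is not reduced.

Step 3
Reactants: 4 (17E)-icos-17-enoic acid; 5 2,2-dimethyl-1,3-dioxane-4,6-dione (Meldrum's acid)
Product: 6 5-[(17E)-1-hydroxyicos-17-en-1-ylidene]-2,2-dimethyl-1,3-dioxane-4,6-dione
Conditions: DCC, DMAP, CH2Cl2, 0 → 20 °C
Reagents that add atoms: none
Why: Carbodiimide-mediated C-acylation of Meldrum's acid is the standard entry to acyl Meldrum's acids and does not touch the remote alkene.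

Step 4
Reactants: 7 tert-butyl(dimethyl)(prop-2-yn-1-yloxy)silane
Product: 9 1-[tert-butyl(dimethyl)silyl]-3-iodoprop-2-yn-1-ol (racemic), via dilithio alkoxide 8 (not isolated)
Conditions: n-BuLi (2.2 equiv), THF, −78 → −20 °C; I2 (1.0 equiv), −78 °C; aq. NH4Cl
Reagents that add atoms: iodine, II
Why: Metalation at the acetylenic and propargylic positions should trigger a 1,2-retro-Brook (O→C) silyl shift to 8, whose acetylide carbon is then iodinated by I2.

Step 5
Reactants: 9 1-[tert-butyl(dimethyl)silyl]-3-iodoprop-2-yn-1-ol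
Product: 10 (2Z)-1-[tert-butyl(dimethyl)silyl]-3-iodoprop-2-en-1-ol (racemic)
Conditions: 2-nitrobenzenesulfonohydrazide, Et3N, THF/i-PrOH, 20 °C
Reagents that add atoms: none
Why: Diimide generated in the flask adds hydrogen syn to the iodoalkyne (diimide semireduction) and should give the (Z)-iodoalkene without cleaving the C–I or C–Si bond.

Step 6
Reactants: 6 acyl Meldrum's acid; 10 (2Z)-1-[tert-butyl(dimethyl)silyl]-3-iodoprop-2-en-1-ol
Product: 12 (2Z)-1-[tert-butyl(dimethyl)silyl]-3-iodoprop-2-en-1-yl (19E)-3-oxodocos-19-enoate, via acylketene 11 (not isolated)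
Conditions: toluene, 85 °C
Reagents that add atoms: none
Why: Thermolysis of 6 should release acetone and CO2 to give acylketene 11, which the hindered alcohol 10 traps under neutral conditions (alcoholysis of an acyl Meldrum's acid).

Step 7
Reactants: 12 β-keto ester
Product: 13 (2Z)-1-[tert-butyl(dimethyl)silyl]-3-iodoprop-2-en-1-yl (2Z,19E)-3-{[tert-butyl(dimethyl)silyl]oxy}docosa-2,19-dienoate
Conditions: LiHMDS, THF, −78 °C; TBSOTf, −78 → 0 °C
Reagents that add atoms: tert-butyldimethylsilyl trifluoromethanesulfonate, CC(C)(C)[Si](C)(C)OS(=O)(=O)C(F)(F)F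
Why: O-silylation of the chelated, U-shaped lithium enolate of the β-keto ester should give the (Z)-enol silyl ether (silyloxy group cis to the ester carbonyl), the geometry that later fixes the C4/C5 relative configuration.

Step 8
Reactants: 13 (Z)-enol silyl ether ester
Product: 18 (4RS,5RS)-4,5-bis{[tert-butyl(dimethyl)silyl]oxy}-5-[(16E)-nonadec-16-en-1-yl]cyclohex-2-en-1-one (racemic trans), via vinyllithium 14 (not isolated), via alkoxide 15 (not isolated), via trienolate 16 (not isolated), via cyclohexadienolate 17 (not isolated)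
Conditions: t-BuLi (2.05 equiv), THF, −100 °C; DMPU, −78 → −40 °C; t-BuOH (0.3 equiv), −40 → 20 °C; AcOH, −40 °C
Reagents that add atoms: none
Why: Proposed new method: iodine–lithium exchange gives vinyllithium 14, which attacks its own ester carbonyl through a five-membered transition state (Parham-type cycliacylation) and expels the C4 alkoxide, so that the acyl carbon moves from O4 to C2 (C1–C2) to give 15; the α-silyl alkoxide of 15 then undergoes a 1,2-Brook shift because the C4 carbanion is the terminus of trienolate 16. Trienolate 16, the 3-oxidohexatriene C4=C3–C2=C1–C6=C5, should close the six-membered carbocycle by a thermally allowed disrotatory 6π-electrocyclization (formally a 6-endo vinylogous Michael addition, C4–C5) to dienolate 17, which is protonated at C6 on quench; because the Brook step first delivers the C1=C2 isomer with the oxido group syn to C3, substoichiometric t-BuOH is added as a proton shuttle so that the enolate geometry equilibrates and only the U-shaped isomer is drained. The closest known reaction types are the Parham cyclization of halo esters, the Brook-rearrangement-triggered annulations of silyl carbinols and acylsilanes, and the alkoxide-mediated cyclization of phorone to isophorone through its trienolate; their merger in one flask has not been shown. The relative configuration follows from disrotation: the (Z) C5=C6 bond holds the C5 oxygen inside and the chain outside, allylic 1,3-strain places the C4 siloxy group outside, and one inside and one outside oxygen give the trans-diol with O4 cis to the chain; the product is racemic and the absolute configuration is set in step 10. The step needs exchange to outrun addition of t-BuLi to the ester, acyl transfer only through the five-membered ring and a single carbanion site, which the −100 °C exchange, the cis iodoalkene and the silyl relay secure; masking C5 as its enol silyl ether removes the acidic C6 protons of a 1,3-dicarbonyl that would otherwise quench every anion of the cascade.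

Step 9
Reactants: 18 racemic trans-bis(silyl ether)
Product: 19 (4RS,5RS)-4,5-dihydroxy-5-[(16E)-nonadec-16-en-1-yl]cyclohex-2-en-1-one (racemic trans-diol)
Conditions: HF (48 % aq.), MeCN, 0 → 20 °C
Reagents that add atoms: none
Why: Fluoride-driven cleavage of the secondary and the tertiary silyl ether under weakly acidic conditions should leave the β-hydroxy ketone and the E alkene intact.

Step 10
Reactants: 19 racemic trans-diol
Product: 20 (4S,5S)-4,5-dihydroxy-5-[(16E)-nonadec-16-en-1-yl]cyclohex-2-en-1-one
Conditions: Burkholderia cepacia lipase, vinyl acetate, t-BuOMe, 30 °C, stopped near half conversion; chromatography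
Reagents that add atoms: none
Why: Lipase-catalysed transesterification (kinetic resolution) should acylate the (4R)-alcohol faster, as the empirical size rule for secondary alcohols predicts with C5 as the large substituent, so that the unreacted alcohol is recovered as the (4S,5S) enantiomer.

Compound list
1 | 16-bromohexadecanoic acid | OC(=O)CCCCCCCCCCCCCCCBr | starting material
2 | but-1-yne | CCC#C | starting material
3 | icos-17-ynoic acid | CCC#CCCCCCCCCCCCCCCCC(=O)O | intermediate
4 | (17E)-icos-17-enoic acid | CC/C=C/CCCCCCCCCCCCCCCC(=O)O | intermediate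
5 | 2,2-dimethyl-1,3-dioxane-4,6-dione (Meldrum's acid) | CC1(C)OC(=O)CC(=O)O1 | starting material
6 | 5-[(17E)-1-hydroxyicos-17-en-1-ylidene]-2,2-dimethyl-1,3-dioxane-4,6-dione | CC/C=C/CCCCCCCCCCCCCCCC(O)=C1C(=O)OC(C)(C)OC1=O | intermediate
7 | tert-butyl(dimethyl)(prop-2-yn-1-yloxy)silane | C#CCO[Si](C)(C)C(C)(C)C | starting material
8 | lithium 1-[tert-butyl(dimethyl)silyl]-3-lithioprop-2-yn-1-olate (racemic) | [Li]C#CC(O[Li])[Si](C)(C)C(C)(C)C | intermediate
9 | 1-[tert-butyl(dimethyl)silyl]-3-iodoprop-2-yn-1-ol (racemic) | OC(C#CI)[Si](C)(C)C(C)(C)C | intermediate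
10 | (2Z)-1-[tert-butyl(dimethyl)silyl]-3-iodoprop-2-en-1-ol (racemic) | OC(/C=C\I)[Si](C)(C)C(C)(C)C | intermediate
11 | (19E)-docosa-1,19-diene-1,3-dione (acylketene) | CC/C=C/CCCCCCCCCCCCCCCC(=O)C=C=O | intermediate
12 | (2Z)-1-[tert-butyl(dimethyl)silyl]-3-iodoprop-2-en-1-yl (19E)-3-oxodocos-19-enoate (racemic) | CC/C=C/CCCCCCCCCCCCCCCC(=O)CC(=O)OC(/C=C\I)[Si](C)(C)C(C)(C)C | intermediate
13 | (2Z)-1-[tert-butyl(dimethyl)silyl]-3-iodoprop-2-en-1-yl (2Z,19E)-3-{[tert-butyl(dimethyl)silyl]oxy}docosa-2,19-dienoate (racemic) | CC/C=C/CCCCCCCCCCCCCCC/C(O[Si](C)(C)C(C)(C)C)=C/C(=O)OC(/C=C\I)[Si](C)(C)C(C)(C)C | intermediate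
14 | (2Z)-1-[tert-butyl(dimethyl)silyl]-3-lithioprop-2-en-1-yl (2Z,19E)-3-{[tert-butyl(dimethyl)silyl]oxy}docosa-2,19-dienoate | CC/C=C/CCCCCCCCCCCCCCC/C(O[Si](C)(C)C(C)(C)C)=C/C(=O)OC(/C=C\[Li])[Si](C)(C)C(C)(C)C | intermediate
15 | lithium (2Z,5Z,22E)-1-[tert-butyl(dimethyl)silyl]-6-{[tert-butyl(dimethyl)silyl]oxy}-4-oxopentacosa-2,5,22-trien-1-olate | CC/C=C/CCCCCCCCCCCCCCC/C(O[Si](C)(C)C(C)(C)C)=C/C(=O)/C=C\C(O[Li])[Si](C)(C)C(C)(C)C | intermediate
16 | lithium (1E,3E,5Z,22E)-1,6-bis{[tert-butyl(dimethyl)silyl]oxy}pentacosa-1,3,5,22-tetraen-4-olate (ring-closing geometry) | CC/C=C/CCCCCCCCCCCCCCC/C(O[Si](C)(C)C(C)(C)C)=C/C(O[Li])=C\C=C\O[Si](C)(C)C(C)(C)C | intermediate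
17 | lithium trans-3,4-bis{[tert-butyl(dimethyl)silyl]oxy}-3-[(16E)-nonadec-16-en-1-yl]cyclohexa-1,5-dien-1-olate (racemic) | CC/C=C/CCCCCCCCCCCCCCC[C@]1(O[Si](C)(C)C(C)(C)C)C=C(O[Li])C=C[C@@H]1O[Si](C)(C)C(C)(C)C.CC/C=C/CCCCCCCCCCCCCCC[C@@]1(O[Si](C)(C)C(C)(C)C)C=C(O[Li])C=C[C@H]1O[Si](C)(C)C(C)(C)C | intermediate
18 | (4RS,5RS)-4,5-bis{[tert-butyl(dimethyl)silyl]oxy}-5-[(16E)-nonadec-16-en-1-yl]cyclohex-2-en-1-one (racemic trans) | CC/C=C/CCCCCCCCCCCCCCC[C@]1(O[Si](C)(C)C(C)(C)C)CC(=O)C=C[C@@H]1O[Si](C)(C)C(C)(C)C.CC/C=C/CCCCCCCCCCCCCCC[C@@]1(O[Si](C)(C)C(C)(C)C)CC(=O)C=C[C@H]1O[Si](C)(C)C(C)(C)C | intermediate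
19 | (4RS,5RS)-4,5-dihydroxy-5-[(16E)-nonadec-16-en-1-yl]cyclohex-2-en-1-one (racemic trans) | CC/C=C/CCCCCCCCCCCCCCC[C@]1(O)CC(=O)C=C[C@@H]1O.CC/C=C/CCCCCCCCCCCCCCC[C@@]1(O)CC(=O)C=C[C@H]1O | intermediate
20 | (4S,5S)-4,5-dihydroxy-5-[(16E)-nonadec-16-en-1-yl]cyclohex-2-en-1-one | CC/C=C/CCCCCCCCCCCCCCC[C@]1(O)CC(=O)C=C[C@@H]1O | target

Total step count: 10. Longest linear sequence: 8 steps (1, 2, 3, 6, 7, 8, 9, 10); steps 4 and 5 prepare the second fragment.

Steps most likely to fail

Step 8 (proposed new method). The cascade may stop or leak in several ways: the vinyllithium or the trienolate may be protonated before ring closure; the enolate geometry may fail to equilibrate; or the product dienolate may lose silanolate from C5 and then aromatize to a hydroquinone monoether. The fallback uses known chemistry and closes the ring by olefin metathesis. It sets out from 6, which is heated with methanol to methyl (19E)-3-oxodocos-19-enoate F1. Indium-mediated Barbier addition of 3-bromoprop-1-en-1-yl acetate to the ketone (In, THF/H2O) gives methyl (19E)-3-[1-(acetyloxy)prop-2-en-1-yl]-3-hydroxydocos-19-enoate F2 as a diastereomer mixture. MeNH(OMe)·HCl with i-PrMgCl converts the ester into the amide and removes the acetate, giving (19E)-3-hydroxy-3-(1-hydroxyprop-2-en-1-yl)-N-methoxy-N-methyldocos-19-enamide F3. CH2=CHMgBr then gives (21E)-5-hydroxy-5-(1-hydroxyprop-2-en-1-yl)tetracosa-1,21-dien-3-one F4. Ring-closing metathesis with the second-generation Grubbs catalyst at high dilution forms C2=C3. Chromatographic removal of the racemic cis-4,5-dihydroxy-5-[(16E)-nonadec-16-en-1-yl]cyclohex-2-en-1-one F5 returns the sequence to the route at 19.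

Step 4. n-BuLi may attack silicon, or the propargylic position may not be metalated, so that the silyl group does not migrate to carbon. The fallback protects the alkyne carbon first and iodinates by silicon–iodine exchange. It sets out from 7: n-BuLi then Me3SiCl gives tert-butyl(dimethyl){[3-(trimethylsilyl)prop-2-yn-1-yl]oxy}silane F6. t-BuLi (THF, −78 → −40 °C) effects the retro-Brook shift on the monoanion to 1-[tert-butyl(dimethyl)silyl]-3-(trimethylsilyl)prop-2-yn-1-ol F7. N-iodosuccinimide with catalytic AgNO3 in DMF replaces the alkynyl silyl group by iodine and returns to the route at 9.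

Step 10. Acylation of the hindered C4 hydroxyl may be slow or discriminate poorly between the enantiomers. The fallback resolves through covalent diastereomers. It sets out from 19, which is esterified at O4 with (2S)-methoxy(phenyl)acetic acid (DCC, DMAP). Chromatography separates (1S,6S)-6-hydroxy-6-[(16E)-nonadec-16-en-1-yl]-4-oxocyclohex-2-en-1-yl (2S)-methoxy(phenyl)acetate F8 from its (1R,6R) diastereomer F9. Methanolysis of F8 (K2CO3, MeOH, 0 °C) returns to the route at 20.

Further compounds
F1 | step 8 | methyl (19E)-3-oxodocos-19-enoate | CC/C=C/CCCCCCCCCCCCCCCC(=O)CC(=O)OC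
F2 | step 8 | methyl (19E)-3-[1-(acetyloxy)prop-2-en-1-yl]-3-hydroxydocos-19-enoate (diastereomer mixture) | CC/C=C/CCCCCCCCCCCCCCCC(O)(CC(=O)OC)C(OC(C)=O)C=C
F3 | step 8 | (19E)-3-hydroxy-3-(1-hydroxyprop-2-en-1-yl)-N-methoxy-N-methyldocos-19-enamide | CC/C=C/CCCCCCCCCCCCCCCC(O)(CC(=O)N(C)OC)C(O)C=C
F4 | step 8 | (21E)-5-hydroxy-5-(1-hydroxyprop-2-en-1-yl)tetracosa-1,21-dien-3-one | CC/C=C/CCCCCCCCCCCCCCCC(O)(CC(=O)C=C)C(O)C=C
F5 | step 8 | (4RS,5SR)-4,5-dihydroxy-5-[(16E)-nonadec-16-en-1-yl]cyclohex-2-en-1-one (racemic cis) | CC/C=C/CCCCCCCCCCCCCCC[C@]1(O)CC(=O)C=C[C@H]1O.CC/C=C/CCCCCCCCCCCCCCC[C@@]1(O)CC(=O)C=C[C@@H]1O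
F6 | step 4 | tert-butyl(dimethyl){[3-(trimethylsilyl)prop-2-yn-1-yl]oxy}silane | C[Si](C)(C)C#CCO[Si](C)(C)C(C)(C)C
F7 | step 4 | 1-[tert-butyl(dimethyl)silyl]-3-(trimethylsilyl)prop-2-yn-1-ol (racemic) | C[Si](C)(C)C#CC(O)[Si](C)(C)C(C)(C)C
F8 | step 10 | (1S,6S)-6-hydroxy-6-[(16E)-nonadec-16-en-1-yl]-4-oxocyclohex-2-en-1-yl (2S)-methoxy(phenyl)acetate | CC/C=C/CCCCCCCCCCCCCCC[C@]1(O)CC(=O)C=C[C@@H]1OC(=O)[C@@H](OC)c1ccccc1
F9 | step 10 | (1R,6R)-6-hydroxy-6-[(16E)-nonadec-16-en-1-yl]-4-oxocyclohex-2-en-1-yl (2S)-methoxy(phenyl)acetate | CC/C=C/CCCCCCCCCCCCCCC[C@@]1(O)CC(=O)C=C[C@H]1OC(=O)[C@@H](OC)c1ccccc1
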